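The flavanonol core is cut at two bonds of ring C, O1–C8a and C4–C4a. Ring A holds O1 on C8a and the ketone carbon C4 on the adjacent C4a, with the C5 oxygen next to C4a and hydrogen at C8: the exact 1,2-relationship, and the exact polarity, that a 3-alkoxy aryne offers to a nucleophile–electrophile pair. One fluoride-triggered operation joins 3,5-bis(benzyloxy)benzyne to the silyl-masked alkoxide of an enantiopure anti α-benzyloxy-β-hydroxy ester and closes ring C with both stereocentres already in place. The precursors are an ortho-silylaryl triflate and an aldol-derived hydroxy ester; the 1,1-dimethylallyl group comes last by Claisen shift from O5 to C6.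

Key step: step 8

Assumption: in step 5 the aldehyde is taken to attack the face of the sulfur-chelated titanium enolate opposite the 4-benzyl group, which makes the (S)-auxiliary the source of the (2R,3R) adduct; should the anti adduct prove to be the (2S,3S) antipode, the (R)-auxiliary would be used and nothing else would change.

Step 1
Reactants: 1 3,5-bis(benzyloxy)phenol
Product: 2 3,5-bis(benzyloxy)phenyl N-isopropylcarbamate
Conditions: i-PrNCO, Et3N (cat.), CH2Cl2, rt
Reagents that add atoms: isopropyl isocyanate, CC(C)N=C=O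
Why: Amine-catalysed addition of the phenol to the isocyanate (carbamoylation) should be clean and installs a strong ortho-directing group that can later be removed under mild base.

Step 2
Reactants: 2 3,5-bis(benzyloxy)phenyl N-isopropylcarbamate
Product: 6 3,5-bis(benzyloxy)-2-(trimethylsilyl)phenyl N-isopropylcarbamate, via N-silyl carbamate 3 (not isolated), via ortho-lithiated carbamate 4 (not isolated), via doubly silylated carbamate 5 (not isolated)
Conditions: TBSOTf, TMEDA, Et2O, 0 °C to rt; n-BuLi, TMEDA, −78 °C; TMSCl, −78 °C to rt; aq. NaHSO4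
Reagents that add atoms: chlorotrimethylsilane, C[Si](C)(C)Cl
Why: Directed ortho-metalation: once the N–H is masked in the flask as its silyl derivative, the carbamate and the neighbouring benzyloxy group together steer n-BuLi to the carbon between them (C2 and C6 are equivalent by symmetry), the aryllithium is trapped by TMSCl, and the labile N-silyl group is hydrolysed on acidic work-up.

Step 3
Reactants: 6 3,5-bis(benzyloxy)-2-(trimethylsilyl)phenyl N-isopropylcarbamate
Product: 8 3,5-bis(benzyloxy)-2-(trimethylsilyl)phenyl trifluoromethanesulfonate, via silylphenol 7 (not isolated)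
Conditions: DBU, Et2NH, MeCN, 40 °C; then PhNTf2, rt
Reagents that add atoms: N-phenylbis(trifluoromethanesulfonimide), O=S(=O)(N(c1ccccc1)S(=O)(=O)C(F)(F)F)C(F)(F)F
Why: Base-induced E1cB cleavage of the N-monoalkyl carbamate releases isopropyl isocyanate (scavenged by Et2NH) and the phenoxide, which the mild triflating agent sulfonylates in the same flask without touching the C–Si bond (one-pot carbamate cleavage and O-triflation).

Step 4
Reactants: 9 (S)-4-benzyl-1,3-oxazolidine-2-thione; 10 (benzyloxy)acetyl chloride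
Product: 11 (4S)-4-benzyl-3-[(benzyloxy)acetyl]-1,3-oxazolidine-2-thione
Conditions: Et3N, CH2Cl2, 0 °C to rt
Reagents that add atoms: none
Why: N-Acylation of the auxiliary by the acid chloride gives the glycolyl imide, whose thiocarbonyl later serves both as a ligand for titanium and as the activating group for mild auxiliary removal.

Step 5
Reactants: 11 (4S)-4-benzyl-3-[(benzyloxy)acetyl]-1,3-oxazolidine-2-thione; 12 4-(benzyloxy)benzaldehyde
Product: 14 (4S)-4-benzyl-3-[(2R,3R)-2-(benzyloxy)-3-[4-(benzyloxy)phenyl]-3-hydroxypropanoyl]-1,3-oxazolidine-2-thione, via chlorotitanium enolate 13 (not isolated)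
Conditions: TiCl4, i-Pr2NEt, CH2Cl2, −78 °C; then 12 premixed with TiCl4, −78 °C; aq. NH4Cl
Reagents that add atoms: none
Why: Titanium-mediated anti-selective glycolate aldol addition: soft enolisation gives the (Z)-enolate, which meets the TiCl4-bound aldehyde in an open transition state, so that the anti relationship follows from the enolate geometry and the absolute configuration of both new centres (2R,3R) from the 4-benzyl group of the auxiliary, which shields one enolate face.

Step 6
Reactants: 14 (4S)-4-benzyl-3-[(2R,3R)-2-(benzyloxy)-3-[4-(benzyloxy)phenyl]-3-hydroxypropanoyl]-1,3-oxazolidine-2-thione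
Product: 15 methyl (2R,3R)-2-(benzyloxy)-3-[4-(benzyloxy)phenyl]-3-hydroxypropanoate
Conditions: MeOH, imidazole, CH2Cl2, rt
Reagents that add atoms: methanol, CO
Why: Imidazole-catalysed methanolysis (acyl transfer) of the activated N-acyl oxazolidinethione should free the recoverable auxiliary under conditions too mild for retro-aldol cleavage or epimerisation next to the ester.

Step 7
Reactants: 15 methyl (2R,3R)-2-(benzyloxy)-3-[4-(benzyloxy)phenyl]-3-hydroxypropanoate
Product: 16 methyl (2R,3R)-2-(benzyloxy)-3-[4-(benzyloxy)phenyl]-3-[(trimethylsilyl)oxy]propanoate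
Conditions: TMSCl, imidazole, CH2Cl2, 0 °C; non-aqueous work-up
Reagents that add atoms: chlorotrimethylsilane, C[Si](C)(C)Cl
Why: Routine O-silylation of a secondary alcohol turns the hydroxyl into a latent alkoxide that fluoride can unmask without leaving an O–H proton in the flask.

Step 8
Reactants: 8 3,5-bis(benzyloxy)-2-(trimethylsilyl)phenyl trifluoromethanesulfonate; 16 methyl (2R,3R)-2-(benzyloxy)-3-[4-(benzyloxy)phenyl]-3-[(trimethylsilyl)oxy]propanoate
Product: 20 (2R,3R)-3,5,7-tris(benzyloxy)-2-[4-(benzyloxy)phenyl]-2,3-dihydro-4H-chromen-4-one, via cesium alkoxide 17 (not isolated), via 3,5-bis(benzyloxy)benzyne 18 (not isolated), via aryl anion 19 (not isolated)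
Conditions: CsF, 18-crown-6, THF, 0 °C to rt
Reagents that add atoms: none
Why: Proposed new method: fluoride removes the trimethylsilyl group from each partner, so that 8 loses triflate to give aryne 18 while 16 gives alkoxide 17 with no O–H proton; 17 adds to the aryne carbon remote from the flanking benzyloxy group (O1–C8a), and the resulting aryl anion 19 at C4a attacks the methyl ester and expels methoxide (C4–C4a). The closest known reaction type is the CsF-mediated annulation of ortho-silylaryl triflates with methyl salicylates to xanthones (O-arylation followed by acyl capture), and arynes are known to arylate aliphatic alcohols at oxygen. Ring C closes by 6-exo-trig attack of the aryl anion on the ester carbonyl. No stereocentre is created: C2 and C3 are those of the anti aldol product, no bond to either is broken, and the anti pair therefore becomes the 2,3-trans ring. The regioselectivity needed (oxygen to C8a, anion at C4a) is secured by the inductive and distorting effect of the C5 benzyloxy group next to the triple bond, and the chemoselectivity needed (acyl capture ahead of protonation) by releasing the nucleophile from a silyl ether, with the α-benzyloxy group unable to act as a nucleophile.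

Step 9
Reactants: 20 (2R,3R)-3,5,7-tris(benzyloxy)-2-[4-(benzyloxy)phenyl]-2,3-dihydro-4H-chromen-4-one
Product: 21 (2R,3R)-3,5,7-trihydroxy-2-(4-hydroxyphenyl)-2,3-dihydro-4H-chromen-4-one
Conditions: H2 (1 atm), 10% Pd/C, EtOAc/MeOH, rt
Reagents that add atoms: none
Why: Catalytic hydrogenolysis of the three aryl benzyl ethers and the one alkyl benzyl ether is routine on flavanones at ambient pressure, where the ketone, the ring C–O bond and both stereocentres should be left alone.

Step 10
Reactants: 21 (2R,3R)-3,5,7-trihydroxy-2-(4-hydroxyphenyl)-2,3-dihydro-4H-chromen-4-one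
Product: 22 (2R,3R)-3,7-bis[(tert-butyldimethylsilyl)oxy]-2-{4-[(tert-butyldimethylsilyl)oxy]phenyl}-5-hydroxy-2,3-dihydro-4H-chromen-4-one
Conditions: TBSCl, imidazole, DMF, rt
Reagents that add atoms: tert-butyl(chloro)dimethylsilane, CC(C)(C)[Si](C)(C)Cl
Why: Selective O-silylation: the two free phenols and the secondary alcohol should be silylated, while the 5-hydroxyl, held in a strong hydrogen bond to the C4 carbonyl, is the least nucleophilic oxygen and should stay free, so that no alcohol competes in the next step.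

Step 11
Reactants: 22 (2R,3R)-3,7-bis[(tert-butyldimethylsilyl)oxy]-2-{4-[(tert-butyldimethylsilyl)oxy]phenyl}-5-hydroxy-2,3-dihydro-4H-chromen-4-one; 23 3-methylbut-2-en-1-ol
Product: 25 (2R,3R)-3,7-bis[(tert-butyldimethylsilyl)oxy]-2-{4-[(tert-butyldimethylsilyl)oxy]phenyl}-5-[(3-methylbut-2-en-1-yl)oxy]-2,3-dihydro-4H-chromen-4-one, via prenyloxyphosphonium ion 24 (not isolated)
Conditions: PPh3, DIAD, THF, 0 °C to rt
Reagents that add atoms: none
Why: Mitsunobu etherification: the chelated 5-OH is the only acidic site left, and it displaces the oxyphosphonium group at the primary carbon of the activated allylic alcohol under neutral conditions that spare the base-sensitive hydroxy ketone core.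

Step 12
Reactants: 25 (2R,3R)-3,7-bis[(tert-butyldimethylsilyl)oxy]-2-{4-[(tert-butyldimethylsilyl)oxy]phenyl}-5-[(3-methylbut-2-en-1-yl)oxy]-2,3-dihydro-4H-chromen-4-one
Product: 27 (2R,3R)-3,7-bis[(tert-butyldimethylsilyl)oxy]-2-{4-[(tert-butyldimethylsilyl)oxy]phenyl}-5-hydroxy-6-(2-methylbut-3-en-2-yl)-2,3-dihydro-4H-chromen-4-one, via ortho dienone 26 (not isolated)
Conditions: PhNEt2, 190 °C (sealed tube)
Reagents that add atoms: none
Why: Aromatic Claisen rearrangement: the [3,3] shift from O5 can reach only C6, since the other ortho carbon is C4a, it transposes the allyl unit so that the 1,1-dimethylallyl group results, and enolisation of the dienone restores the hydrogen-bonded 5-OH.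

Step 13
Reactants: 27 (2R,3R)-3,7-bis[(tert-butyldimethylsilyl)oxy]-2-{4-[(tert-butyldimethylsilyl)oxy]phenyl}-5-hydroxy-6-(2-methylbut-3-en-2-yl)-2,3-dihydro-4H-chromen-4-one
Product: 28 (2R,3R)-3,5,7-trihydroxy-2-(4-hydroxyphenyl)-6-(2-methylbut-3-en-2-yl)-2,3-dihydro-4H-chromen-4-one
Conditions: HF·pyridine, pyridine, THF, 0 °C to rt
Reagents that add atoms: none
Why: Fluoride-mediated desilylation under buffered, mildly acidic conditions should remove the two aryl silyl ethers and the alkyl silyl ether without acid strong enough to hydrate or cyclise the terminal alkene and without base that could open ring C.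

Compound list

1 | 3,5-bis(benzyloxy)phenol | Oc1cc(OCc2ccccc2)cc(OCc2ccccc2)c1 | starting material
2 | 3,5-bis(benzyloxy)phenyl N-isopropylcarbamate | CC(C)NC(=O)Oc1cc(OCc2ccccc2)cc(OCc2ccccc2)c1 | intermediate
3 | 3,5-bis(benzyloxy)phenyl N-(tert-butyldimethylsilyl)-N-isopropylcarbamate (not isolated) | CC(C)N(C(=O)Oc1cc(OCc2ccccc2)cc(OCc2ccccc2)c1)[Si](C)(C)C(C)(C)C | intermediate
4 | 2-lithio derivative of 3, lithium on the ring carbon between the carbamate and a benzyloxy group (not isolated) | CC(C)N(C(=O)Oc1cc(OCc2ccccc2)cc(OCc2ccccc2)c1[Li])[Si](C)(C)C(C)(C)C | intermediate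
5 | 3,5-bis(benzyloxy)-2-(trimethylsilyl)phenyl N-(tert-butyldimethylsilyl)-N-isopropylcarbamate (not isolated) | CC(C)N(C(=O)Oc1cc(OCc2ccccc2)cc(OCc2ccccc2)c1[Si](C)(C)C)[Si](C)(C)C(C)(C)C | intermediate
6 | 3,5-bis(benzyloxy)-2-(trimethylsilyl)phenyl N-isopropylcarbamate | CC(C)NC(=O)Oc1cc(OCc2ccccc2)cc(OCc2ccccc2)c1[Si](C)(C)C | intermediate
7 | 3,5-bis(benzyloxy)-2-(trimethylsilyl)phenol, present as its amidinium phenoxide (not isolated) | Oc1cc(OCc2ccccc2)cc(OCc2ccccc2)c1[Si](C)(C)C | intermediate
8 | 3,5-bis(benzyloxy)-2-(trimethylsilyl)phenyl trifluoromethanesulfonate | C[Si](C)(C)c1c(OCc2ccccc2)cc(OCc2ccccc2)cc1OS(=O)(=O)C(F)(F)F | intermediate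
9 | (S)-4-benzyl-1,3-oxazolidine-2-thione | S=C1N[C@@H](Cc2ccccc2)CO1 | starting material
10 | (benzyloxy)acetyl chloride | O=C(Cl)COCc1ccccc1 | starting material
11 | (4S)-4-benzyl-3-[(benzyloxy)acetyl]-1,3-oxazolidine-2-thione | O=C(COCc1ccccc1)N1C(=S)OC[C@@H]1Cc1ccccc1 | intermediate
12 | 4-(benzyloxy)benzaldehyde | O=Cc1ccc(OCc2ccccc2)cc1 | starting material
13 | (Z)-trichlorotitanium enolate of 11 (not isolated) | Cl[Ti](Cl)(Cl)O/C(=C\OCc1ccccc1)N1C(=S)OC[C@@H]1Cc1ccccc1 | intermediate
14 | (4S)-4-benzyl-3-[(2R,3R)-2-(benzyloxy)-3-[4-(benzyloxy)phenyl]-3-hydroxypropanoyl]-1,3-oxazolidine-2-thione (anti adduct) | O=C([C@H](OCc1ccccc1)[C@@H](c1ccc(OCc2ccccc2)cc1)O)N1C(=S)OC[C@@H]1Cc1ccccc1 | intermediate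
15 | methyl (2R,3R)-2-(benzyloxy)-3-[4-(benzyloxy)phenyl]-3-hydroxypropanoate (anti) | COC(=O)[C@H](OCc1ccccc1)[C@@H](c1ccc(OCc2ccccc2)cc1)O | intermediate
16 | methyl (2R,3R)-2-(benzyloxy)-3-[4-(benzyloxy)phenyl]-3-[(trimethylsilyl)oxy]propanoate | COC(=O)[C@H](OCc1ccccc1)[C@@H](c1ccc(OCc2ccccc2)cc1)O[Si](C)(C)C | intermediate
17 | cesium alkoxide of 15 (not isolated) | COC(=O)[C@H](OCc1ccccc1)[C@@H](c1ccc(OCc2ccccc2)cc1)[O-].[Cs+] | intermediate
18 | 3,5-bis(benzyloxy)benzyne (not isolated) | C1#CC(OCc2ccccc2)=CC(OCc2ccccc2)=C1 | intermediate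
19 | aryl cesium formed by O-arylation of 17 at the future C8a, carbanion at the future C4a between the ether oxygen and a benzyloxy group, configuration as in 15 (not isolated) | COC(=O)[C@H](OCc1ccccc1)[C@@H](c1ccc(OCc2ccccc2)cc1)Oc1cc(OCc2ccccc2)cc(OCc2ccccc2)[c-]1.[Cs+] | intermediate
20 | (2R,3R)-3,5,7-tris(benzyloxy)-2-[4-(benzyloxy)phenyl]-2,3-dihydro-4H-chromen-4-one (2,3-trans) | c1c(OCc3ccccc3)cc2c(c1OCc4ccccc4)C(=O)[C@H](OCc6ccccc6)[C@@H](c5ccc(OCc7ccccc7)cc5)O2 | intermediate
21 | (2R,3R)-3,5,7-trihydroxy-2-(4-hydroxyphenyl)-2,3-dihydro-4H-chromen-4-one (dihydrokaempferol) | c1c(O)cc2c(c1O)C(=O)[C@H](O)[C@@H](c3ccc(O)cc3)O2 | intermediate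
22 | (2R,3R)-3,7-bis[(tert-butyldimethylsilyl)oxy]-2-{4-[(tert-butyldimethylsilyl)oxy]phenyl}-5-hydroxy-2,3-dihydro-4H-chromen-4-one | c1c(O[Si](C)(C)C(C)(C)C)cc2c(c1O)C(=O)[C@H](O[Si](C)(C)C(C)(C)C)[C@@H](c3ccc(O[Si](C)(C)C(C)(C)C)cc3)O2 | intermediate
23 | 3-methylbut-2-en-1-ol (prenyl alcohol) | CC(C)=CCO | starting material
24 | [(3-methylbut-2-en-1-yl)oxy]triphenylphosphonium ion (not isolated) | CC(C)=CCO[P+](c1ccccc1)(c1ccccc1)c1ccccc1 | intermediate
25 | (2R,3R)-3,7-bis[(tert-butyldimethylsilyl)oxy]-2-{4-[(tert-butyldimethylsilyl)oxy]phenyl}-5-[(3-methylbut-2-en-1-yl)oxy]-2,3-dihydro-4H-chromen-4-one | c1c(O[Si](C)(C)C(C)(C)C)cc2c(c1OCC=C(C)C)C(=O)[C@H](O[Si](C)(C)C(C)(C)C)[C@@H](c3ccc(O[Si](C)(C)C(C)(C)C)cc3)O2 | intermediate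
26 | ortho dienone: 6-(2-methylbut-3-en-2-yl)-6H-chromene-4,5-dione tautomer of 27, C6 configuration unassigned (not isolated) | C=CC(C)(C)C1C(=O)C2=C(C=C1O[Si](C)(C)C(C)(C)C)O[C@H](c1ccc(O[Si](C)(C)C(C)(C)C)cc1)[C@@H](O[Si](C)(C)C(C)(C)C)C2=O | intermediate
27 | (2R,3R)-3,7-bis[(tert-butyldimethylsilyl)oxy]-2-{4-[(tert-butyldimethylsilyl)oxy]phenyl}-5-hydroxy-6-(2-methylbut-3-en-2-yl)-2,3-dihydro-4H-chromen-4-one | C=CC(C)(C)c1c(O[Si](C)(C)C(C)(C)C)cc2c(c1O)C(=O)[C@H](O[Si](C)(C)C(C)(C)C)[C@@H](c3ccc(O[Si](C)(C)C(C)(C)C)cc3)O2 | intermediate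
28 | (2R,3R)-3,5,7-trihydroxy-2-(4-hydroxyphenyl)-6-(2-methylbut-3-en-2-yl)-2,3-dihydro-4H-chromen-4-one (CNP0527000.1) | C=CC(C)(C)c1c(O)cc2c(c1O)C(=O)[C@H](O)[C@@H](c1ccc(O)cc1)O2 | target

Total step count: 13. Longest linear sequence: 10 steps (steps 4 to 13); the triflate branch (steps 1 to 3) joins at step 8.

Steps most likely to fail

Step 8 (new method). The aryl anion may be quenched before it reaches the ester carbonyl, either by a proton from the medium or by internal abstraction of the hydrogen next to the ester, so that the sequence stops at O-arylation. The unmasked alkoxide may also fragment by retro-aldol cleavage, and liberated methoxide may open ring C. The fallback uses known chemistry and closes the ring by electrophilic instead of anionic acylation. It sets out from hydroxy ester 15 and silyl triflate 8. With CsF in MeCN at rt the free alcohol should undergo the known O–H insertion of arynes, with the same regiochemistry, to give methyl (2R,3R)-2-(benzyloxy)-3-[4-(benzyloxy)phenyl]-3-[3,5-bis(benzyloxy)phenoxy]propanoate F1. Neutral ester cleavage with Me3SnOH in 1,2-dichloroethane at 80 °C should give (2R,3R)-2-(benzyloxy)-3-[4-(benzyloxy)phenyl]-3-[3,5-bis(benzyloxy)phenoxy]propanoic acid F2 without β-elimination. Trifluoroacetic anhydride in CH2Cl2 at 0 °C should then effect intramolecular Friedel–Crafts acylation at either of the two equivalent positions ortho to the ether oxygen of the highly activated ring, which returns the route to 20.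

Step 5. The open transition state may give insufficient anti/syn discrimination, and excess TiCl4 may ionise the electron-rich benzylic titanium aldolate. The fallback reaches the anti relationship by a syn aldol addition followed by inversion. It sets out from acid chloride 10. Acylation of the antipodal auxiliary (R)-4-benzyl-1,3-oxazolidine-2-thione (Et3N, CH2Cl2) should give (4R)-4-benzyl-3-[(benzyloxy)acetyl]-1,3-oxazolidine-2-thione F3. The syn-selective titanium glycolate aldol addition to 12 (TiCl4, i-Pr2NEt, N-methyl-2-pyrrolidinone, CH2Cl2, −78 to 0 °C), which runs through a closed chair transition state and is well established for glycolyl imides, should give (4R)-4-benzyl-3-[(2R,3S)-2-(benzyloxy)-3-[4-(benzyloxy)phenyl]-3-hydroxypropanoyl]-1,3-oxazolidine-2-thione F4. Mitsunobu inversion of the carbinol with 4-nitrobenzoic acid (PPh3, DIAD, toluene, −20 °C) should give (4R)-4-benzyl-3-[(2R,3R)-2-(benzyloxy)-3-[4-(benzyloxy)phenyl]-3-[(4-nitrobenzoyl)oxy]propanoyl]-1,3-oxazolidine-2-thione F5. K2CO3 in MeOH at 0 °C should cleave both the aryl ester and the auxiliary and return the route to 15.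

Step 12. The ortho dienone may undergo a further Cope shift to C8 (the para product) instead of enolising, prolonged heating may isomerise the 1,1-dimethylallyl group, and the temperature may cost silyl groups or stereochemical integrity at C2. The fallback installs the group by cross-coupling at low temperature. It sets out from 22. N-Iodosuccinimide in DMF at rt should iodinate the position ortho to the free, chelated 5-hydroxyl, as is known for 5-hydroxy-7-alkoxy flavonoids, to give (2R,3R)-3,7-bis[(tert-butyldimethylsilyl)oxy]-2-{4-[(tert-butyldimethylsilyl)oxy]phenyl}-5-hydroxy-6-iodo-2,3-dihydro-4H-chromen-4-one F6. A Suzuki–Miyaura allyl–aryl coupling with 4,4,5,5-tetramethyl-2-(3-methylbut-2-en-1-yl)-1,3,2-dioxaborolane (Pd(OAc)2 with a bulky biarylphosphine chosen for coupling at the γ carbon of the allylboronate, K3PO4, THF/H2O, 40 °C) should deliver the branched 1,1-dimethylallyl arene and return the route to 27.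

Further compounds

F1 | step 8 | methyl (2R,3R)-2-(benzyloxy)-3-[4-(benzyloxy)phenyl]-3-[3,5-bis(benzyloxy)phenoxy]propanoate | COC(=O)[C@H](OCc1ccccc1)[C@@H](c1ccc(OCc2ccccc2)cc1)Oc1cc(OCc2ccccc2)cc(OCc2ccccc2)c1
F2 | step 8 | (2R,3R)-2-(benzyloxy)-3-[4-(benzyloxy)phenyl]-3-[3,5-bis(benzyloxy)phenoxy]propanoic acid | OC(=O)[C@H](OCc1ccccc1)[C@@H](c1ccc(OCc2ccccc2)cc1)Oc1cc(OCc2ccccc2)cc(OCc2ccccc2)c1
F3 | step 5 | (4R)-4-benzyl-3-[(benzyloxy)acetyl]-1,3-oxazolidine-2-thione | O=C(COCc1ccccc1)N1C(=S)OC[C@H]1Cc1ccccc1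
F4 | step 5 | (4R)-4-benzyl-3-[(2R,3S)-2-(benzyloxy)-3-[4-(benzyloxy)phenyl]-3-hydroxypropanoyl]-1,3-oxazolidine-2-thione | O=C([C@H](OCc1ccccc1)[C@H](c1ccc(OCc2ccccc2)cc1)O)N1C(=S)OC[C@H]1Cc1ccccc1
F5 | step 5 | (4R)-4-benzyl-3-[(2R,3R)-2-(benzyloxy)-3-[4-(benzyloxy)phenyl]-3-[(4-nitrobenzoyl)oxy]propanoyl]-1,3-oxazolidine-2-thione | O=C([C@H](OCc1ccccc1)[C@@H](c1ccc(OCc2ccccc2)cc1)OC(=O)c1ccc(cc1)[N+](=O)[O-])N1C(=S)OC[C@H]1Cc1ccccc1
F6 | step 12 | (2R,3R)-3,7-bis[(tert-butyldimethylsilyl)oxy]-2-{4-[(tert-butyldimethylsilyl)oxy]phenyl}-5-hydroxy-6-iodo-2,3-dihydro-4H-chromen-4-one | Ic1c(O[Si](C)(C)C(C)(C)C)cc2c(c1O)C(=O)[C@H](O[Si](C)(C)C(C)(C)C)[C@@H](c3ccc(O[Si](C)(C)C(C)(C)C)cc3)O2
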